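Ring C of the flavan half is built one atom short, as a cis-2-aryl-3-(hydroxymethyl)-2,3-dihydrobenzofuran made by enantioselective carbenoid C–H insertion. Solvolysis of its mesylate then moves the electron-rich ring A carbon C4a (flanked by O5 and O1) from C3 to the exocyclic carbon through a phenonium ion, and water enters C3 anti to it: one operation expands the furan to the pyran ring, creates C4 and sets the 2,3-cis alcohol with C2–O1 intact. The spiro unit (rings D and E) is then fused on O7/C8 by oxa-Michael addition to an aurone and palladium-catalysed enolate arylation of the C8 bromide.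

Key step: step 7

Remark: flavan numbering is used for rings A–C (O1, C2, C3, C4, C4a, C5–C8, C8a; ring B on C2); ring D is the dihydrofuran on C7–C8 (O7, Cα, spiro carbon), rings E and F are the benzofuranone, ring G is the aryl on Cα; compounds 1, 3, 16 and 18 are taken as commercial, and the catalyst antipode named in step 5 is assumed to be the one that gives the drawn configuration.

Step 1
Reactants: 1 2′,4′,6′-trihydroxyacetophenone
Product: 2 1-[2,6-dihydroxy-4-(tosyloxy)phenyl]ethan-1-one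
Conditions: TsCl (1.0 equiv), K2CO3, acetone, 0 °C to rt
Reagents that add atoms: p-toluenesulfonyl chloride, Cc1ccc(cc1)S(=O)(=O)Cl
Why: The 4-hydroxyl is the only one not hydrogen-bonded to the acetyl group and is the most acidic, so one equivalent of sulfonyl chloride should give chemoselective O-sulfonylation there.

Step 2
Reactants: 2 1-[2,6-dihydroxy-4-(tosyloxy)phenyl]ethan-1-one; 3 4-(benzyloxy)benzyl chloride
Product: 4 1-[2,6-bis{[4-(benzyloxy)benzyl]oxy}-4-(tosyloxy)phenyl]ethan-1-one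
Conditions: 3 (2.4 equiv), K2CO3, Bu4NI (cat.), DMF, 70 °C
Reagents that add atoms: none
Why: Williamson etherification of the two equivalent remaining phenols with the benzylic chloride, the aryl tosylate being inert to carbonate in DMF.

Step 3
Reactants: 4 1-[2,6-bis{[4-(benzyloxy)benzyl]oxy}-4-(tosyloxy)phenyl]ethan-1-one
Product: 6 methyl 2-[2,6-bis{[4-(benzyloxy)benzyl]oxy}-4-(tosyloxy)phenyl]-2-oxoacetate, via arylglyoxylic acid 5 (not isolated)
Conditions: SeO2, pyridine, 100 °C; then MeI, K2CO3, DMF, rt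
Reagents that add atoms: selenium dioxide, O=[Se]=O; iodomethane, CI
Why: Riley oxidation of the aryl methyl ketone with SeO2 in pyridine should give the arylglyoxylic acid, which is esterified in the same flask by carboxylate alkylation.

Step 4
Reactants: 6 methyl 2-[2,6-bis{[4-(benzyloxy)benzyl]oxy}-4-(tosyloxy)phenyl]-2-oxoacetate
Product: 8 methyl 2-diazo-2-[2,6-bis{[4-(benzyloxy)benzyl]oxy}-4-(tosyloxy)phenyl]acetate, via tosylhydrazone 7 (not isolated)
Conditions: TsNHNH2, toluene, 80 °C; then DBU, CH2Cl2, rt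
Reagents that add atoms: p-toluenesulfonyl hydrazide, Cc1ccc(cc1)S(=O)(=O)NN
Why: Condensation of the activated keto group with tosylhydrazide and base-induced loss of sulfinate (Bamford–Stevens reaction) is the standard way from an aryl glyoxylate to the aryl diazoacetate.

Step 5
Reactants: 8 methyl 2-diazo-2-[2,6-bis{[4-(benzyloxy)benzyl]oxy}-4-(tosyloxy)phenyl]acetate
Product: 9 methyl (2S,3R)-2-[4-(benzyloxy)phenyl]-4-{[4-(benzyloxy)benzyl]oxy}-6-(tosyloxy)-2,3-dihydrobenzofuran-3-carboxylate (2,3-cis)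
Conditions: Rh2(R-PTTL)4 [dirhodium tetrakis(N-phthaloyl-(R)-tert-leucinate)] (1 mol %), toluene, −60 °C
Reagents that add atoms: none
Why: The divalent rhodium carbenoid inserts into the benzylic O–CH2 bond of either of the two equivalent ortho ethers (intramolecular 1,5 C–H insertion) and closes the dihydrofuran, the chiral carboxylate catalyst setting C2 and delivering the kinetic 2,3-cis ester as known for 2-(benzyloxy)aryl diazoacetates with this catalyst class.

Step 6
Reactants: 9 methyl (2S,3R)-2-[4-(benzyloxy)phenyl]-4-{[4-(benzyloxy)benzyl]oxy}-6-(tosyloxy)-2,3-dihydrobenzofuran-3-carboxylate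
Product: 10 [(2S,3S)-2-[4-(benzyloxy)phenyl]-4-{[4-(benzyloxy)benzyl]oxy}-6-(tosyloxy)-2,3-dihydrobenzofuran-3-yl]methanol (2,3-cis)
Conditions: i-Bu2AlH, CH2Cl2, −78 °C to 0 °C
Reagents that add atoms: none
Why: Ester reduction with i-Bu2AlH at low temperature is non-basic, so the epimerizable C3 centre of the cis ester is kept and the aryl tosylate is untouched.

Step 7
Reactants: 10 [(2S,3S)-2-[4-(benzyloxy)phenyl]-4-{[4-(benzyloxy)benzyl]oxy}-6-(tosyloxy)-2,3-dihydrobenzofuran-3-yl]methanol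
Product: 12 (2R,3R)-2-[4-(benzyloxy)phenyl]-5-{[4-(benzyloxy)benzyl]oxy}-7-(tosyloxy)chroman-3-ol (2,3-cis), via primary mesylate 11 (not isolated)
Conditions: MsCl, Et3N, CH2Cl2, 0 °C; then HFIP/H2O (4:1), 2,6-lutidine, 45 °C
Reagents that add atoms: water, O
Why: Ionization of the primary mesylate is assisted by ring A carbon C3a (dihydrobenzofuran numbering; the later C4a), which is ortho to two ether oxygens, to give a bridged phenonium (spirocyclopropane arenium) ion, and water opens this ion at the old ring carbon C3 from the side opposite to the migrating carbon, so that the five-membered ring O1–C2–C3–C3a–C7a becomes the six-membered ring C (a Wagner–Meerwein 1,2-aryl shift with ring expansion). The closest known reaction type is the solvolytic ring expansion of 1-indanylmethyl sulfonates to 2-tetralyl derivatives through aryl-bridged ions (neophyl-type rearrangement). No new ring is closed by an end-to-end cyclization: the aryl carbon first bridges to the exocyclic carbon (3-exo-tet, Ar1-3 participation) and the old C3–aryl bond of the bridged ion is then broken, which turns the ring from five into six members. C2 is not involved and keeps its configuration, and the new C3–O bond forms with inversion (anti to the migrating aryl carbon), so the 2,3-cis alcohol 10 can only give the 2,3-cis (2R,3R) flavan-3-ol. The step needs opening of the bridged ion at C3 and not at the exocyclic CH2 (which only returns 10) and capture by water before proton loss or ionization of the benzylic C2–O1 bond; the strain of the bicyclic bridged ion, the two donor oxygens on the migrating carbon, and the strongly ionizing but buffered medium should secure this.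

Step 8
Reactants: 12 (2R,3R)-2-[4-(benzyloxy)phenyl]-5-{[4-(benzyloxy)benzyl]oxy}-7-(tosyloxy)chroman-3-ol
Product: 13 (2R,3R)-3-(benzyloxy)-2-[4-(benzyloxy)phenyl]-5-{[4-(benzyloxy)benzyl]oxy}-7-(tosyloxy)chromane
Conditions: NaH, BnBr, Bu4NI (cat.), DMF, 0 °C
Reagents that add atoms: benzyl bromide, BrCc1ccccc1
Why: Williamson O-benzylation masks the axial secondary alcohol against palladium-mediated oxidation in step 13, alkylation at 0 °C being faster than sulfonyl transfer from the aryl tosylate.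

Step 9
Reactants: 13 (2R,3R)-3-(benzyloxy)-2-[4-(benzyloxy)phenyl]-5-{[4-(benzyloxy)benzyl]oxy}-7-(tosyloxy)chromane
Product: 14 (2R,3R)-3-(benzyloxy)-2-[4-(benzyloxy)phenyl]-5-{[4-(benzyloxy)benzyl]oxy}-8-bromo-7-(tosyloxy)chromane
Conditions: NBS (1.05 equiv), CH2Cl2, −40 °C to 0 °C
Reagents that add atoms: N-bromosuccinimide, O=C1CCC(=O)N1Br
Why: Electrophilic aromatic bromination of ring A should go to C8, ortho to the tied-back ring oxygen O1 and para to O5, as known for 5,7-di-O-protected flavan-3-ols, while C6 is shielded by the bulky O5 ether and the tosylate.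

Step 10
Reactants: 14 (2R,3R)-3-(benzyloxy)-2-[4-(benzyloxy)phenyl]-5-{[4-(benzyloxy)benzyl]oxy}-8-bromo-7-(tosyloxy)chromane
Product: 15 (2R,3R)-3-(benzyloxy)-2-[4-(benzyloxy)phenyl]-5-{[4-(benzyloxy)benzyl]oxy}-8-bromochroman-7-ol
Conditions: KOH, dioxane/H2O, 80 °C
Reagents that add atoms: none
Why: Hydroxide attacks sulfur of the aryl sulfonate (S–O cleavage) to free O7, and because ring B carries no free para-hydroxyl the C2–O1 bond cannot open through a quinone methide, so C2 is not epimerized.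

Step 11
Reactants: 16 4,6-dihydroxybenzofuran-3(2H)-one
Product: 17 4,6-bis(benzyloxy)benzofuran-3(2H)-one
Conditions: BnBr (2.2 equiv), K2CO3, DMF, rt
Reagents that add atoms: benzyl bromide, BrCc1ccccc1
Why: Williamson O-benzylation of both phenols with carbonate at room temperature, where O-alkylation is favoured over alkylation at C2.

Step 12
Reactants: 17 4,6-bis(benzyloxy)benzofuran-3(2H)-one; 18 4-(benzyloxy)benzaldehyde
Product: 19 (Z)-4,6-bis(benzyloxy)-2-[4-(benzyloxy)benzylidene]benzofuran-3(2H)-one (aurone)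
Conditions: neutral Al2O3, CH2Cl2, rt
Reagents that add atoms: none
Why: Aldol (Knoevenagel-type) condensation of the acidic C2 methylene with the aldehyde should give the aurone as the thermodynamically favoured Z isomer.

Step 13
Reactants: 15 (2R,3R)-3-(benzyloxy)-2-[4-(benzyloxy)phenyl]-5-{[4-(benzyloxy)benzyl]oxy}-8-bromochroman-7-ol; 19 (Z)-4,6-bis(benzyloxy)-2-[4-(benzyloxy)benzylidene]benzofuran-3(2H)-one
Product: 21 fully protected target (flavan half 2R,3R with 3-O-benzyl 4′-O-benzyl 5-O-[4-(benzyloxy)benzyl]; spiro carbon R; Cα R; rings F and G O-benzylated), via oxa-Michael adduct 20 (not isolated)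
Conditions: Cs2CO3, Pd2(dba)3 (5 mol %), DIFLUORPHOS (12 mol %, whichever antipode gives the drawn configuration of 21), toluene, rt then 90 °C
Reagents that add atoms: none
Why: Reversible base-mediated oxa-Michael addition of phenoxide O7 to the aurone gives enolate 20, whose zerovalent-palladium-catalysed intramolecular α-arylation by the C8–Br bond (5-exo closure of ring D) is irreversible and forms the quaternary spiro carbon; allylic 1,3-strain in the enolate holds the benzylic C–H in the enolate plane so that ring G should end cis to the furanone oxygen, while the sense of the new pair relative to the remote flavan centres is left to the chiral bisphosphine acting on the equilibrating epimers of 20 (dynamic kinetic resolution), any minor diastereomer being removed by chromatography.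

Step 14
Reactants: 21 fully protected target
Product: 22 CNP0228515.2 (target)
Conditions: H2 (1 atm), Pd(OH)2/C, THF/MeOH, rt
Reagents that add atoms: none
Why: Hydrogenolysis removes all benzyl-type ethers (as toluene and p-cresol), the cyclic benzylic ethers at C2 and Cα and the aryl ketone being slower to react at 1 atm and room temperature, so no stereocentre is touched.

Compound list
1 | 2′,4′,6′-trihydroxyacetophenone | CC(=O)c1c(O)cc(O)cc1O | starting material
2 | 1-[2,6-dihydroxy-4-(tosyloxy)phenyl]ethan-1-one | CC(=O)c1c(O)cc(OS(=O)(=O)c2ccc(C)cc2)cc1O | intermediate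
3 | 4-(benzyloxy)benzyl chloride | ClCc1ccc(OCc2ccccc2)cc1 | starting material
4 | 1-[2,6-bis{[4-(benzyloxy)benzyl]oxy}-4-(tosyloxy)phenyl]ethan-1-one | CC(=O)c1c(OCc2ccc(OCc3ccccc3)cc2)cc(OS(=O)(=O)c2ccc(C)cc2)cc1OCc1ccc(OCc2ccccc2)cc1 | intermediate
5 | 2-[2,6-bis{[4-(benzyloxy)benzyl]oxy}-4-(tosyloxy)phenyl]-2-oxoacetic acid | OC(=O)C(=O)c1c(OCc2ccc(OCc3ccccc3)cc2)cc(OS(=O)(=O)c2ccc(C)cc2)cc1OCc1ccc(OCc2ccccc2)cc1 | intermediate
6 | methyl 2-[2,6-bis{[4-(benzyloxy)benzyl]oxy}-4-(tosyloxy)phenyl]-2-oxoacetate | COC(=O)C(=O)c1c(OCc2ccc(OCc3ccccc3)cc2)cc(OS(=O)(=O)c2ccc(C)cc2)cc1OCc1ccc(OCc2ccccc2)cc1 | intermediate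
7 | N-tosylhydrazone of 6 | COC(=O)C(=NNS(=O)(=O)c1ccc(C)cc1)c1c(OCc2ccc(OCc3ccccc3)cc2)cc(OS(=O)(=O)c2ccc(C)cc2)cc1OCc1ccc(OCc2ccccc2)cc1 | intermediate
8 | methyl 2-diazo-2-[2,6-bis{[4-(benzyloxy)benzyl]oxy}-4-(tosyloxy)phenyl]acetate | COC(=O)C(=[N+]=[N-])c1c(OCc2ccc(OCc3ccccc3)cc2)cc(OS(=O)(=O)c2ccc(C)cc2)cc1OCc1ccc(OCc2ccccc2)cc1 | intermediate
9 | methyl (2S,3R)-2-[4-(benzyloxy)phenyl]-4-{[4-(benzyloxy)benzyl]oxy}-6-(tosyloxy)-2,3-dihydrobenzofuran-3-carboxylate (2,3-cis) | COC(=O)[C@@H]1c2c(OCc3ccc(OCc4ccccc4)cc3)cc(OS(=O)(=O)c3ccc(C)cc3)cc2O[C@@H]1c1ccc(OCc2ccccc2)cc1 | intermediate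
10 | [(2S,3S)-2-[4-(benzyloxy)phenyl]-4-{[4-(benzyloxy)benzyl]oxy}-6-(tosyloxy)-2,3-dihydrobenzofuran-3-yl]methanol (2,3-cis) | OC[C@@H]1c2c(OCc3ccc(OCc4ccccc4)cc3)cc(OS(=O)(=O)c3ccc(C)cc3)cc2O[C@@H]1c1ccc(OCc2ccccc2)cc1 | intermediate
11 | methanesulfonate of 10 | CS(=O)(=O)OC[C@@H]1c2c(OCc3ccc(OCc4ccccc4)cc3)cc(OS(=O)(=O)c3ccc(C)cc3)cc2O[C@@H]1c1ccc(OCc2ccccc2)cc1 | intermediate
12 | (2R,3R)-2-[4-(benzyloxy)phenyl]-5-{[4-(benzyloxy)benzyl]oxy}-7-(tosyloxy)chroman-3-ol (2,3-cis) | O[C@@H]1Cc2c(OCc3ccc(OCc4ccccc4)cc3)cc(OS(=O)(=O)c3ccc(C)cc3)cc2O[C@@H]1c1ccc(OCc2ccccc2)cc1 | intermediate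
13 | (2R,3R)-3-(benzyloxy)-2-[4-(benzyloxy)phenyl]-5-{[4-(benzyloxy)benzyl]oxy}-7-(tosyloxy)chromane | C(c1ccccc1)O[C@@H]1Cc2c(OCc3ccc(OCc4ccccc4)cc3)cc(OS(=O)(=O)c3ccc(C)cc3)cc2O[C@@H]1c1ccc(OCc2ccccc2)cc1 | intermediate
14 | (2R,3R)-3-(benzyloxy)-2-[4-(benzyloxy)phenyl]-5-{[4-(benzyloxy)benzyl]oxy}-8-bromo-7-(tosyloxy)chromane | C(c1ccccc1)O[C@@H]1Cc2c(OCc3ccc(OCc4ccccc4)cc3)cc(OS(=O)(=O)c3ccc(C)cc3)c(Br)c2O[C@@H]1c1ccc(OCc2ccccc2)cc1 | intermediate
15 | (2R,3R)-3-(benzyloxy)-2-[4-(benzyloxy)phenyl]-5-{[4-(benzyloxy)benzyl]oxy}-8-bromochroman-7-ol | C(c1ccccc1)O[C@@H]1Cc2c(OCc3ccc(OCc4ccccc4)cc3)cc(O)c(Br)c2O[C@@H]1c1ccc(OCc2ccccc2)cc1 | intermediate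
16 | 4,6-dihydroxybenzofuran-3(2H)-one | O=C1COc2cc(O)cc(O)c12 | starting material
17 | 4,6-bis(benzyloxy)benzofuran-3(2H)-one | O=C1COc2cc(OCc3ccccc3)cc(OCc3ccccc3)c12 | intermediate
18 | 4-(benzyloxy)benzaldehyde | O=Cc1ccc(OCc2ccccc2)cc1 | starting material
19 | (Z)-4,6-bis(benzyloxy)-2-[4-(benzyloxy)benzylidene]benzofuran-3(2H)-one | O=C1/C(=C/c2ccc(OCc3ccccc3)cc2)Oc2cc(OCc3ccccc3)cc(OCc3ccccc3)c12 | intermediate
20 | oxa-Michael adduct: 4,6-bis(benzyloxy)-2-{[4-(benzyloxy)phenyl](aryloxy)methyl}benzofuran-3(2H)-one, aryloxy = O7 of 15 (both epimers at the two new centres, interconverting) | O=C1C(C(Oc2cc(OCc3ccc(OCc4ccccc4)cc3)c3C[C@@H](OCc4ccccc4)[C@@H](c4ccc(OCc5ccccc5)cc4)Oc3c2Br)c2ccc(OCc3ccccc3)cc2)Oc2cc(OCc3ccccc3)cc(OCc3ccccc3)c12 | intermediate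
21 | fully protected target: flavan half (2R,3R) with 3-O-benzyl, 4′-O-benzyl and 5-O-[4-(benzyloxy)benzyl]; spiro carbon R; Cα R with ring G cis to the furanone oxygen; rings F and G O-benzylated | O=C1c2c(OCc4ccccc4)cc(OCc4ccccc4)cc2O[C@@]13c1c(cc(OCc4ccc(OCc5ccccc5)cc4)c4c1O[C@H](c1ccc(OCc5ccccc5)cc1)[C@H](OCc1ccccc1)C4)O[C@@H]3c1ccc(OCc4ccccc4)cc1 | intermediate
22 | CNP0228515.2: flavan half (2R,3R), spiro carbon R, Cα R | O=C1c2c(O)cc(O)cc2O[C@@]12c1c(cc(O)c3c1O[C@H](c1ccc(O)cc1)[C@H](O)C3)O[C@@H]2c1ccc(O)cc1 | target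

Total step count: 14. Longest linear sequence: 12 steps (steps 1 to 10, then 13 and 14); steps 11 and 12 make the aurone branch.

Steps most likely to fail

Step 7: the bridged ion may be captured at the exocyclic CH2 (return to 10), or it may lose a proton faster than water attacks C3, and aryl participation may be slowed by the ring constraint. The fallback sets out from 10 and returns at 12. The mesylate 11 is heated in dry HFIP with 2,6-di-tert-butylpyridine, so that the ring expansion ends in proton loss and should give (2S)-2-[4-(benzyloxy)phenyl]-5-{[4-(benzyloxy)benzyl]oxy}-7-(tosyloxy)-2H-chromene F1. Hydroboration–oxidation (BH3·THF, then NaBO3·4H2O) adds boron at C3 anti to ring B and should give the 2,3-trans flavan-3-ol F2. Dess–Martin periodinane should then give the flavan-3-one F3, and LiBH(s-Bu)3 at −78 °C reduces it from the face opposite to ring B to the 2,3-cis alcohol 12. In this variant the ring is still expanded by the aryl shift, but C3 is set by hydride delivery and not by the anti opening.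

Step 13: oxidative addition at the hindered C8–Br bond may be slow, so that protodebromination or Heck-type insertion into the aurone competes, and discrimination between the two epimers of 20 may be poor. The fallback sets out from 14 and 17 and returns at 21. Intermolecular palladium-catalysed α-arylation of 17 with bromide 14 (Pd(OAc)2, XPhos, K3PO4, toluene, 100 °C) should give the 2-(flavan-8-yl)benzofuranone F7. KOH in aqueous dioxane then frees O7 to give the phenol F8. Acid-catalysed cyclocondensation of F8 with aldehyde 18 (diphenyl phosphate or a chiral phosphoric acid, 4 Å molecular sieves, CH2Cl2) should form the Cα–spiro bond by aldol addition of the enol and the Cα–O7 bond by capture of the benzylic cation, giving 21 after separation of the spiro diastereomers.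

Step 5: the carbenoid, twisted by its two ortho ethers, may insert with eroded cis selectivity, or the cis ester may epimerize at C3. The fallback sets out from 9 (as a cis/trans mixture) and returns at 12. DBU in toluene equilibrates the mixture to the 2,3-trans ester F4, and i-Bu2AlH gives the trans alcohol F5. The mesylation and solvolysis of step 7, through the trans mesylate F6, should then give the 2,3-trans flavan-3-ol F2. Oxidation to the flavan-3-one F3 and LiBH(s-Bu)3 reduction, as described under step 7, lead to 12.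

Further compounds
F1 | step 7 | (2S)-2-[4-(benzyloxy)phenyl]-5-{[4-(benzyloxy)benzyl]oxy}-7-(tosyloxy)-2H-chromene | C1=Cc2c(OCc3ccc(OCc4ccccc4)cc3)cc(OS(=O)(=O)c3ccc(C)cc3)cc2O[C@@H]1c1ccc(OCc2ccccc2)cc1
F2 | step 7 | (2R,3S)-2-[4-(benzyloxy)phenyl]-5-{[4-(benzyloxy)benzyl]oxy}-7-(tosyloxy)chroman-3-ol (2,3-trans) | O[C@H]1Cc2c(OCc3ccc(OCc4ccccc4)cc3)cc(OS(=O)(=O)c3ccc(C)cc3)cc2O[C@@H]1c1ccc(OCc2ccccc2)cc1
F3 | step 7 | (2R)-2-[4-(benzyloxy)phenyl]-5-{[4-(benzyloxy)benzyl]oxy}-7-(tosyloxy)chroman-3-one | O=C1Cc2c(OCc3ccc(OCc4ccccc4)cc3)cc(OS(=O)(=O)c3ccc(C)cc3)cc2O[C@@H]1c1ccc(OCc2ccccc2)cc1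
F4 | step 5 | methyl (2S,3S)-2-[4-(benzyloxy)phenyl]-4-{[4-(benzyloxy)benzyl]oxy}-6-(tosyloxy)-2,3-dihydrobenzofuran-3-carboxylate (2,3-trans) | COC(=O)[C@H]1c2c(OCc3ccc(OCc4ccccc4)cc3)cc(OS(=O)(=O)c3ccc(C)cc3)cc2O[C@@H]1c1ccc(OCc2ccccc2)cc1
F5 | step 5 | [(2S,3R)-2-[4-(benzyloxy)phenyl]-4-{[4-(benzyloxy)benzyl]oxy}-6-(tosyloxy)-2,3-dihydrobenzofuran-3-yl]methanol (2,3-trans) | OC[C@H]1c2c(OCc3ccc(OCc4ccccc4)cc3)cc(OS(=O)(=O)c3ccc(C)cc3)cc2O[C@@H]1c1ccc(OCc2ccccc2)cc1
F6 | step 5 | methanesulfonate of F5 | CS(=O)(=O)OC[C@H]1c2c(OCc3ccc(OCc4ccccc4)cc3)cc(OS(=O)(=O)c3ccc(C)cc3)cc2O[C@@H]1c1ccc(OCc2ccccc2)cc1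
F7 | step 13 | 4,6-bis(benzyloxy)-2-{(2R,3R)-3-(benzyloxy)-2-[4-(benzyloxy)phenyl]-5-{[4-(benzyloxy)benzyl]oxy}-7-(tosyloxy)chroman-8-yl}benzofuran-3(2H)-one (epimers at the benzofuranone C2) | O=C1C(c2c(OS(=O)(=O)c3ccc(C)cc3)cc(OCc3ccc(OCc4ccccc4)cc3)c3C[C@@H](OCc4ccccc4)[C@@H](c4ccc(OCc5ccccc5)cc4)Oc23)Oc2cc(OCc3ccccc3)cc(OCc3ccccc3)c12
F8 | step 13 | 4,6-bis(benzyloxy)-2-{(2R,3R)-3-(benzyloxy)-2-[4-(benzyloxy)phenyl]-5-{[4-(benzyloxy)benzyl]oxy}-7-hydroxychroman-8-yl}benzofuran-3(2H)-one (epimers at the benzofuranone C2) | O=C1C(c2c(O)cc(OCc3ccc(OCc4ccccc4)cc3)c3C[C@@H](OCc4ccccc4)[C@@H](c4ccc(OCc5ccccc5)cc4)Oc23)Oc2cc(OCc3ccccc3)cc(OCc3ccccc3)c12
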